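The runs are calculated for substances that don't exist, noise included.

**Violet's clue.** In the violet run, the first reading shows Z at 0.0611 M when only 0.0440 M of D has gone in. So Z is not made from D one to one. It appears to form from E and X by themselves, and D then drains it.

- violet: E 0.075 M; X 0.075 M; D 2.2 equiv (fed, over 15 min); run made earlier; the fed solution adds 0.20 times the starting volume
- flask: E 0.050 M; D 2.20 equiv (fed, over 15 min); X 0.050 M; time 2.5 h; the fed solution adds 0.20 times the starting volume

violet run (percent of the E and X together charged)

| time / min | Z / % | G / % |
|---|---|---|
| 4.00 | 40.7 | 1.1 |
| 6.00 | 40.5 | 3.3 |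
| 10.0 | 37.4 | 8.8 |
| 15.0 | 30.9 | 16.3 |
| 25.0 | 24.7 | 27.1 |
| 50.0 | 20.8 | 36.3 |

(readings scatter by 1 percentage point)

- the moment within 2.5 h at which there is most Z, in min
- the amount of Z, in percent of the E and X together charged, at that time
- earliest time at which at least nineteen twentieths of that best amount are there, in min
- latest time at which they still are

- D is single-handed; E and X are mirror images of each other, charged as a racemate, each of them at the stated concentration
- charges are per starting volume, the dose included; the dosed solution carries all of it
- the handed part of D does not stay in what it makes, so the products of the two hands are mirror images too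

**One number.** Take P as the plateau of Z. I assume the drain is proportional to [D], and [D] climbs linearly during a feed of length T. Integrating gives ln(P/Z) = Θ(t/T) squared. Violet's first reading and its reading at 15.0 min give 0.297 and a read plateau of 41.6%. Θ, the feed number, is the exponent of D's drain on Z at the end of the feed, and on that assumption it scales with concentration, equivalents and T.

**Testing it.** At 10.0 min this gives 36.4% against a reading of 37.4%, a gap inside the scatter.

**This flask.** In this flask Θ is 0.198, so my estimate for the loss of one twentieth of P is 0.127 h, inside the feed. I expect this flask to peak near P. But Θ holds no clock for the rise. Violet already stands near its read plateau at its first reading, so if the rise does not depend on concentration, I place this flask's opening and peak before 4.00 min.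

**The forecast.** It gives 41.5% at 6 min, open from 4 min to 0.15 h, reasoning that “If every step is second order in D, Z depends only on the D exposure”.

**The result.** The flask peaks at 42.5% at 2.44 min, opens at 1.15 min and shuts at 0.121 h, against my 0.127 h.

    E ⇌ Z (K = 1.50, k = 0.0177 /s)
    X ⇌ Z (K = 1.50, k = 0.0177 /s)
    D + X → L (k = 0.00949 /M/s)
    D + E → G (k = 0.0165 /M/s)
    D ⇌ Q (K = 5.16, k = 7.69 × 10⁻⁴ /s)

**Thinner dose.** The neighbour charged with 0.880 equiv of D has Θ = 0.0791, less than the flask's, so the same reckoning again expects a peak near P. It reaches 42.7%, and at 2.50 h it holds 31.5% Z against 16.8% G.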